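What is left of E after its peak is what I need here, so I reckon with the fraction left and not with the fraction made.

| flask | X | remark | time |
|---|---|---|---|
| oak | 2.5 M | run made earlier |  |
| birch | 1.7 M | run made earlier |  |
| east | 2.5 M | a tube with plug flow, the mixed feed as stated, residence time 6.0 min | 6.0 min |
| south-west | 2.5 M | everything together in a closed stirred flask, run for 6.0 min | 6.0 min |
| north-west | 2.5 M | a single well-mixed tank run continuously and read at steady state, 6.0 min in it on average |  |

- oak (time / min: E / %): 0.833: 21.7; 2.00: 28.1; 2.50: 28.2; 4.00: 26.3
- birch (time / min: E / %): 0.833: 22.1; 2.00: 27.7; 4.00: 25.4; 6.00: 21.2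

(each reading ± 0.3 percentage points)

- the set-up with the highest amount of E at the outlet or at the end, in percent of the X put in ("none" if the first two lie within 2 percentage points) (east / south-west / north-west / none)
- amount of E at the outlet or at the end, in percent of the X put in, east
- amount of E at the outlet or at the end, in percent of the X put in, south-west
- amount of E at the outlet or at the end, in percent of the X put in, north-west

- the stated concentrations are those of everything mixed, before any reaction; amounts are the same in each set-up
- the earlier runs were made in a closed, stirred flask
- a reading or a percentage of E counts all its forms, free or not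

The oak row at 2.50 min holds the highest reading, 28.2%, and the row at 4.00 min holds 26.3%. I call the fade rate (an apparent first-order rate constant) minus the logarithm of the fraction of E left, per minute between two readings: 0.0465 min⁻¹ as read on oak. Carried from 4.00 min to 6.0 min, it gives 24.0%.

The last two birch rows keep a fraction 0.835 over that same stretch, at a lower charge. Put on the oak reading, that gives 22.0%. So my own range for the closed flask at 6.0 min runs from 22.0% to 24.0%.

A plug of feed in the east tube lives through the same 6.0 min as the south-west flask, from the same charge, so these two tie. The north-west tank, with 6.0 min on average, keeps a fraction 0.782 of E made at its entry, where the flask keeps 0.757. The last two birch rows give a faster fade, 0.0904 min⁻¹, and at the bottom of my range that reckoning puts the tank 2.5 percentage points above the flask, over the margin of 2 points, so the fade gives no verdict by itself. But the rise of E takes time too: the first oak reading gives a rough rise rate of 1.76 min⁻¹, with which the tank completes a fraction 0.914 of the rise. With that factor my tank reads 22.4% at the bottom of my range and 22.6% at the top, which is 0.41 points above and 1.3 points below the flask. The margin is larger than both, so I commit to a tie.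

The forecast says none, with 22.8% for east, 22.8% for south-west and 20.6% for north-west, on the ground that “Plug flow equals the batch flask”. Its tube and flask lie inside my range, but its north-west value is lower than my tank.

    X ⇌ E (K = 0.610, k = 0.460 min⁻¹)
    X ⇌ G (K = 110, k = 0.130 min⁻¹)
    X ⇌ J (K = 1.80, k = 0.0310 min⁻¹)
    X ⇌ Q (K = 25.0, k = 0.370 min⁻¹)
    X + E ⇌ D, settled at all times (K = 16.0 M⁻¹)
    X + E → L (k = 0.170 M⁻¹ min⁻¹)

The answer is none: east and south-west give 22.8% and 22.8%, north-west 22.4%. The north-west outlet still holds 14.1% as X, more than the 6.79% at the end in south-west. Over a further 54.0 min in east, the fade rate 0.0465 min⁻¹ keeps a fraction 0.0812, which turns 22.8% into 1.85%; at 60.0 min the east tube holds 1.74%.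

The runs are calculated with made-up constants, and the scatter is random.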